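**Plan**

Ring atoms: C1 (bears the side chain), C2 (CH2), C3 and C4 (epoxide CH and C–CH3), C5 (CHOH), C6 (CH–O-acyl). Retrosynthesis: both epoxides, the C5 alcohol (to a ketone) and the C6 ester are removed first; then C1–C2 and C4–C5 are cut together; the acyclic remainder is cut at the diene C–C bond and at the side-chain carbinol.
Enabling feature: C6–O and the C1 side chain are cis on adjacent ring carbons next to oxygenated C5, and C2–C3–C4(–CH3) is a but-2-ene-1,3-diyl unit. The ring is therefore read as a cis-vinyl epoxide (C6/C1) carrying a nitrile (C5) plus a crotyl metal (C2–C4).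
Forward: the acyclic C5–C6–C1 chain with the complete side chain is built first (allylation, cross-metathesis, Stille coupling, angelate, Sharpless epoxidation, nitrile). The only carbocycle closes in step 11; C6 ester, C5 alcohol, ring epoxide and side-chain epoxide follow.
Stereochemistry: side-chain carbinol from (S)-BINOL/Ti(OiPr)4 allylation; C6 and C1 from the Sharpless cis-epoxide (C1 by SN2 inversion in the key step); C5 by Luche reduction anti to the C6 ester; ring epoxide directed by C5–OH; side-chain epoxide by the Shi ketone; (R)-2-methylbutanoate and (Z)-angelate are introduced as such.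

Key step: step 11

Remark: (R)-2-methylbutanoic acid, angelic acid, crotyl bromide (E/Z mixture, the allylzinc equilibrates) and the D-fructose-derived Shi ketone are taken as commercial.

**Route**

Step 1
Reactants: 1 acrolein
Product: 3 2-bromoacrolein, via 2,3-dibromopropanal 2 (not isolated)
Conditions: Br2, CH2Cl2, −78 °C; then Et3N, −78 → 0 °C; used at once
Reagents that add atoms: bromine BrBr
Why: Bromine addition to the enal alkene followed by base-induced loss of HBr from the α-position is the standard bromination–dehydrobromination route to 2-bromoacrolein.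

Step 2
Reactants: 3 2-bromoacrolein
Product: 4 (S)-2-bromohexa-1,5-dien-3-ol
Conditions: (S)-BINOL (10 mol%), Ti(OiPr)4 (10 mol%), 4 Å MS, allyltributylstannane, CH2Cl2, −20 °C; aq. NaHCO3
Reagents that add atoms: allyltributylstannane C=CC[Sn](CCCC)(CCCC)CCCC
Why: Keck asymmetric allylation, in which the (S)-BINOL–titanium Lewis acid binds the aldehyde and shields one face so that allyl transfer from tin should set the side-chain carbinol as (S) under catalyst control.

Step 3
Reactants: 4 (S)-2-bromohexa-1,5-dien-3-ol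
Product: 5 (S)-2-bromo-6-methylhepta-1,5-dien-3-ol
Conditions: second-generation Grubbs catalyst (5 mol%), 2-methyl-2-butene (large excess), CH2Cl2, 40 °C
Reagents that add atoms: 2-methyl-2-butene CC=C(C)C
Why: Olefin cross-metathesis with excess 2-methyl-2-butene should turn the terminal allyl group into the prenyl group, while the 2-bromo-1-alkene and the free alcohol are inert to the ruthenium carbene.

Step 4
Reactants: 6 propargyl alcohol
Product: 8 (Z)-3-(tributylstannyl)prop-2-en-1-ol, via lithium vinylalanate 7 (not isolated)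
Conditions: LiAlH4, THF, 0 °C → rt; then Bu3SnOTf, −78 °C → rt; aqueous work-up
Reagents that add atoms: tributyltin trifluoromethanesulfonate CCCC[Sn](CCCC)(CCCC)OS(=O)(=O)C(F)(F)F
Why: trans-Hydroalumination of the propargylic alkoxide gives a five-membered cyclic vinylalanate that is stannylated with retention, so the tin ends up cis to the CH2OH group.

Step 5
Reactants: 8 (Z)-3-(tributylstannyl)prop-2-en-1-ol
Product: 9 (Z)-tert-butyldimethyl{[3-(tributylstannyl)prop-2-en-1-yl]oxy}silane
Conditions: TBSCl, imidazole, CH2Cl2, 0 °C → rt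
Reagents that add atoms: tert-butyldimethylsilyl chloride CC(C)(C)[Si](C)(C)Cl
Why: Standard imidazole-mediated silylation of a primary alcohol.

Step 6
Reactants: 5 (S)-2-bromo-6-methylhepta-1,5-dien-3-ol; 9 (Z)-tert-butyldimethyl{[3-(tributylstannyl)prop-2-en-1-yl]oxy}silane
Product: 10 (2Z,5S)-1-[(tert-butyldimethylsilyl)oxy]-8-methyl-4-methylidenenona-2,7-dien-5-ol
Conditions: Pd(PPh3)4 (5 mol%), CuCl, LiCl, DMSO, 60 °C
Reagents that add atoms: none
Why: Copper-assisted Stille coupling should join the two sp2 carbons with retention of the (Z)-geometry of the stannane, giving the 2-substituted (Z)-diene without touching the free secondary alcohol.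

Step 7
Reactants: 10 (2Z,5S)-1-[(tert-butyldimethylsilyl)oxy]-8-methyl-4-methylidenenona-2,7-dien-5-ol
Product: 11 (2Z,5S)-1-[(tert-butyldimethylsilyl)oxy]-8-methyl-4-methylidenenona-2,7-dien-5-yl (Z)-2-methylbut-2-enoate
Conditions: angelic acid, 2,4,6-trichlorobenzoyl chloride, Et3N, toluene, rt; then 10, 75 °C (no DMAP)
Reagents that add atoms: angelic acid C/C=C(/C)C(=O)O
Why: Yamaguchi-type esterification through the mixed anhydride without a nucleophilic catalyst is the usual way to acylate a secondary alcohol with angelic acid while keeping the (Z)-geometry.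

Step 8
Reactants: 11 (2Z,5S)-1-[(tert-butyldimethylsilyl)oxy]-8-methyl-4-methylidenenona-2,7-dien-5-yl (Z)-2-methylbut-2-enoate
Product: 12 (2Z,5S)-1-hydroxy-8-methyl-4-methylidenenona-2,7-dien-5-yl (Z)-2-methylbut-2-enoate
Conditions: HF·pyridine, pyridine, THF, 0 °C
Reagents that add atoms: none
Why: Buffered fluoride desilylation should cleave the primary allylic silyl ether and leave the ester and the diene untouched.

Step 9
Reactants: 12 (2Z,5S)-1-hydroxy-8-methyl-4-methylidenenona-2,7-dien-5-yl (Z)-2-methylbut-2-enoate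
Product: 13 (3S)-2-[(2R,3S)-3-(hydroxymethyl)oxiran-2-yl]-6-methylhepta-1,5-dien-3-yl (Z)-2-methylbut-2-enoate
Conditions: Ti(OiPr)4 (10 mol%), L-(+)-diethyl tartrate (12 mol%), t-BuOOH, 4 Å MS, CH2Cl2, −20 °C
Reagents that add atoms: tert-butyl hydroperoxide CC(C)(C)OO
Why: Sharpless asymmetric epoxidation, in which the L-(+)-tartrate titanium complex delivers oxygen to one face of the alcohol-bound (Z)-alkene only, should give the cis-epoxide with S configuration at the carbinol-bearing carbon (reagent control) and leave the non-allylic alkenes alone.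

Step 10
Reactants: 13 (3S)-2-[(2R,3S)-3-(hydroxymethyl)oxiran-2-yl]-6-methylhepta-1,5-dien-3-yl (Z)-2-methylbut-2-enoate
Product: 16 (3S)-2-[(2R,3S)-3-cyanooxiran-2-yl]-6-methylhepta-1,5-dien-3-yl (Z)-2-methylbut-2-enoate, via cis-epoxy aldehyde 14 (not isolated), via aldimine 15 (not isolated)
Conditions: TEMPO (10 mol%), PhI(OAc)2 (2.2 equiv), NH4OAc, MeCN/H2O, rt
Reagents that add atoms: ammonium acetate [NH4+].CC(=O)[O-]
Why: Nitroxyl-catalysed oxidation of the primary alcohol to the aldehyde, condensation with ammonia and a second oxidation of the aldimine is a known one-pot alcohol-to-nitrile conversion that does not touch the epoxide stereocentres.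

Step 11
Reactants: 16 (3S)-2-[(2R,3S)-3-cyanooxiran-2-yl]-6-methylhepta-1,5-dien-3-yl (Z)-2-methylbut-2-enoate; 17 crotyl bromide
Product: 21 (3S)-2-[(1S,6R)-6-hydroxy-4-methyl-5-oxocyclohex-3-en-1-yl]-6-methylhepta-1,5-dien-3-yl (Z)-2-methylbut-2-enoate, via crotylzinc bromide 18 (not isolated), via zinc ketimine 19 (not isolated), via cyclised ketimine 20 (not isolated)
Conditions: Zn dust, LiCl, THF, 0 °C, then 17 (forms 18); 16 added at 0 °C, then 40 °C; 1 M aq. citric acid, rt
Reagents that add atoms: water O
Why: Proposed new method: crotylzinc bromide should add through its γ-carbon (six-membered SE2′ transition state) to the nitrile carbon C5, forming C4–C5 and an N-zincio ketimine whose only enolisable position is C4 (the other α-carbon is an epoxide carbon); tautomerisation gives a zinc 2-amino-diene (aza-dienolate) whose γ-carbon C2 attacks the allylic epoxide carbon C1 in a ZnBr2-assisted SN2 opening that closes the ring, and aqueous acid hydrolyses the conjugated N–H ketimine to the enone. The closest known reaction types are the addition of allylic zinc reagents to nitriles (Blaise-type ketone synthesis), the C-alkylation of metalloenamines by epoxides (Stork–Dowd type) and vinyl-epoxide-directed endo epoxide openings; their merger in one flask is new. The carbocycle closes by a 6-endo-tet epoxide opening (6-enolendo with respect to the aza-dienolate); attack through C4 or nitrogen would give three- or four-membered rings, and the 5-exo alternative at C6 is a disfavoured 5-enolendo closure at the non-allylic carbon. The new stereocentre C1 is set by inversion at the cis-epoxide carbon, which places the side chain cis to the C6 oxygen retained from the Sharpless epoxide; C4 is stereogenic only transiently. The step needs γ-selectivity in both C–C bond formations and chemoselectivity for the nitrile over the angelate ester and the epoxide, which the SE2′ pathway of allylzincs, the ring-size constraints and the low basicity of organozinc reagents should secure.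

Step 12
Reactants: 21 (3S)-2-[(1S,6R)-6-hydroxy-4-methyl-5-oxocyclohex-3-en-1-yl]-6-methylhepta-1,5-dien-3-yl (Z)-2-methylbut-2-enoate
Product: 22 (1R,6S)-3-methyl-6-{(3S)-6-methyl-3-[(Z)-2-methylbut-2-enoyloxy]hepta-1,5-dien-2-yl}-2-oxocyclohex-3-en-1-yl (2R)-2-methylbutanoate
Conditions: (R)-2-methylbutanoic acid, EDC·HCl, DMAP (cat.), CH2Cl2, 0 °C
Reagents that add atoms: (R)-2-methylbutanoic acid OC(=O)[C@H](C)CC
Why: Steglich esterification of the only free hydroxyl group at low temperature should acylate C6–OH without epimerising the α-stereocentres of the acid or of the ketone.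

Step 13
Reactants: 22 (1R,6S)-3-methyl-6-{(3S)-6-methyl-3-[(Z)-2-methylbut-2-enoyloxy]hepta-1,5-dien-2-yl}-2-oxocyclohex-3-en-1-yl (2R)-2-methylbutanoate
Product: 23 (1R,2S,6S)-2-hydroxy-3-methyl-6-{(3S)-6-methyl-3-[(Z)-2-methylbut-2-enoyloxy]hepta-1,5-dien-2-yl}cyclohex-3-en-1-yl (2R)-2-methylbutanoate
Conditions: NaBH4, CeCl3·7H2O, MeOH, −78 °C; AcOH quench
Reagents that add atoms: none
Why: Luche reduction enforces 1,2-addition to the enone, and hydride should enter axially, anti to the axial C6 acyloxy group of the conformer with the C1 side chain equatorial, so the C5 alcohol forms cis to C6–O and to C1 (substrate control).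

Step 14
Reactants: 23 (1R,2S,6S)-2-hydroxy-3-methyl-6-{(3S)-6-methyl-3-[(Z)-2-methylbut-2-enoyloxy]hepta-1,5-dien-2-yl}cyclohex-3-en-1-yl (2R)-2-methylbutanoate
Product: 24 (1R,2R,3R,4S,6S)-2-hydroxy-1-methyl-4-{(3S)-6-methyl-3-[(Z)-2-methylbut-2-enoyloxy]hepta-1,5-dien-2-yl}-7-oxabicyclo[4.1.0]heptan-3-yl (2R)-2-methylbutanoate
Conditions: VO(acac)2 (5 mol%), t-BuOOH, CH2Cl2, 0 °C → rt
Reagents that add atoms: tert-butyl hydroperoxide CC(C)(C)OO
Why: Hydroxyl-directed epoxidation, in which the vanadium alkoxide of the allylic C5 alcohol delivers the peroxide oxygen to the same face of the C3=C4 alkene, should give the ring epoxide cis to C5–OH and only at the allylic-alcohol alkene.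

Step 15
Reactants: 24 (1R,2R,3R,4S,6S)-2-hydroxy-1-methyl-4-{(3S)-6-methyl-3-[(Z)-2-methylbut-2-enoyloxy]hepta-1,5-dien-2-yl}-7-oxabicyclo[4.1.0]heptan-3-yl (2R)-2-methylbutanoate
Product: 25 (1R,2R,3R,4S,6S)-4-{(3S)-4-[(2R)-3,3-dimethyloxiran-2-yl]-3-[(Z)-2-methylbut-2-enoyloxy]but-1-en-2-yl}-2-hydroxy-1-methyl-7-oxabicyclo[4.1.0]heptan-3-yl (2R)-2-methylbutanoate (CNP0181486.1)
Conditions: D-fructose-derived Shi ketone (30 mol%), Oxone (2KHSO5·KHSO4·K2SO4), K2CO3, Bu4NHSO4, MeCN/dimethoxymethane/aq. buffer (pH 10.5), 0 °C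
Reagents that add atoms: potassium peroxymonosulfate (KHSO5 of Oxone) [K+].[O-]S(=O)(=O)OO
Why: Shi asymmetric epoxidation, in which the dioxirane of the D-fructose-derived ketone attacks the only electron-rich trisubstituted alkene through the spiro transition state, should give the (R)-epoxide under reagent control, while the 1,1-disubstituted and conjugated alkenes react far more slowly.

**Compound list**

1 | acrolein | C=CC=O | starting material
2 | 2,3-dibromopropanal | O=CC(Br)CBr | intermediate
3 | 2-bromoacrolein | C=C(Br)C=O | intermediate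
4 | (S)-2-bromohexa-1,5-dien-3-ol | C=C(Br)[C@H](CC=C)O | intermediate
5 | (S)-2-bromo-6-methylhepta-1,5-dien-3-ol | C=C(Br)[C@H](CC=C(C)C)O | intermediate
6 | propargyl alcohol | C#CCO | starting material
7 | lithium (Z)-vinylalanate (cyclic 2,5-dihydro-1,2-oxaluminol-2-uide) | [Li+].[AlH2-]1OCC=C1 | intermediate
8 | (Z)-3-(tributylstannyl)prop-2-en-1-ol | OC/C=C\[Sn](CCCC)(CCCC)CCCC | intermediate
9 | (Z)-tert-butyldimethyl{[3-(tributylstannyl)prop-2-en-1-yl]oxy}silane | CC(C)(C)[Si](C)(C)OC/C=C\[Sn](CCCC)(CCCC)CCCC | intermediate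
10 | (2Z,5S)-1-[(tert-butyldimethylsilyl)oxy]-8-methyl-4-methylidenenona-2,7-dien-5-ol | CC(C)(C)[Si](C)(C)OC/C=C\C(=C)[C@H](CC=C(C)C)O | intermediate
11 | (2Z,5S)-1-[(tert-butyldimethylsilyl)oxy]-8-methyl-4-methylidenenona-2,7-dien-5-yl (Z)-2-methylbut-2-enoate | CC(C)(C)[Si](C)(C)OC/C=C\C(=C)[C@H](CC=C(C)C)OC(=O)/C(C)=C\C | intermediate
12 | (2Z,5S)-1-hydroxy-8-methyl-4-methylidenenona-2,7-dien-5-yl (Z)-2-methylbut-2-enoate | OC/C=C\C(=C)[C@H](CC=C(C)C)OC(=O)/C(C)=C\C | intermediate
13 | (3S)-2-[(2R,3S)-3-(hydroxymethyl)oxiran-2-yl]-6-methylhepta-1,5-dien-3-yl (Z)-2-methylbut-2-enoate | OC[C@@H]1O[C@@H]1C(=C)[C@H](CC=C(C)C)OC(=O)/C(C)=C\C | intermediate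
14 | cis-epoxy aldehyde (aldehyde of 13, same configuration) | O=C[C@@H]1O[C@@H]1C(=C)[C@H](CC=C(C)C)OC(=O)/C(C)=C\C | intermediate
15 | N-unsubstituted aldimine of 14 | N=C[C@@H]1O[C@@H]1C(=C)[C@H](CC=C(C)C)OC(=O)/C(C)=C\C | intermediate
16 | (3S)-2-[(2R,3S)-3-cyanooxiran-2-yl]-6-methylhepta-1,5-dien-3-yl (Z)-2-methylbut-2-enoate | N#C[C@@H]1O[C@@H]1C(=C)[C@H](CC=C(C)C)OC(=O)/C(C)=C\C | intermediate
17 | crotyl bromide ((E)-1-bromobut-2-ene, commercial E-rich mixture) | C/C=C/CBr | starting material
18 | crotylzinc bromide | C/C=C/C[Zn]Br | intermediate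
19 | N-zincio ketimine from γ-addition of 18 to 16 (both epimers at the methyl-bearing carbon; in equilibrium with its enamide tautomer) | C=CC(C)C(=N[Zn]Br)[C@@H]1O[C@@H]1C(=C)[C@H](CC=C(C)C)OC(=O)/C(C)=C\C | intermediate
20 | cyclised N–H ketimine, zinc alkoxide of 21 at C6 | C=C([C@H](CC=C(C)C)OC(=O)/C(C)=C\C)[C@@H]1CC=C(C)C(=N)[C@@H]1O[Zn]Br | intermediate
21 | (3S)-2-[(1S,6R)-6-hydroxy-4-methyl-5-oxocyclohex-3-en-1-yl]-6-methylhepta-1,5-dien-3-yl (Z)-2-methylbut-2-enoate | C=C([C@H](CC=C(C)C)OC(=O)/C(C)=C\C)[C@@H]1CC=C(C)C(=O)[C@@H]1O | intermediate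
22 | (1R,6S)-3-methyl-6-{(3S)-6-methyl-3-[(Z)-2-methylbut-2-enoyloxy]hepta-1,5-dien-2-yl}-2-oxocyclohex-3-en-1-yl (2R)-2-methylbutanoate | C=C([C@H](CC=C(C)C)OC(=O)/C(C)=C\C)[C@@H]1CC=C(C)C(=O)[C@@H]1OC(=O)[C@H](C)CC | intermediate
23 | (1R,2S,6S)-2-hydroxy-3-methyl-6-{(3S)-6-methyl-3-[(Z)-2-methylbut-2-enoyloxy]hepta-1,5-dien-2-yl}cyclohex-3-en-1-yl (2R)-2-methylbutanoate | C=C([C@H](CC=C(C)C)OC(=O)/C(C)=C\C)[C@@H]1CC=C(C)[C@H](O)[C@@H]1OC(=O)[C@H](C)CC | intermediate
24 | (1R,2R,3R,4S,6S)-2-hydroxy-1-methyl-4-{(3S)-6-methyl-3-[(Z)-2-methylbut-2-enoyloxy]hepta-1,5-dien-2-yl}-7-oxabicyclo[4.1.0]heptan-3-yl (2R)-2-methylbutanoate | C=C([C@H](CC=C(C)C)OC(=O)/C(C)=C\C)[C@@H]1C[C@@H]2O[C@]2(C)[C@H](O)[C@@H]1OC(=O)[C@H](C)CC | intermediate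
25 | (1R,2R,3R,4S,6S)-4-{(3S)-4-[(2R)-3,3-dimethyloxiran-2-yl]-3-[(Z)-2-methylbut-2-enoyloxy]but-1-en-2-yl}-2-hydroxy-1-methyl-7-oxabicyclo[4.1.0]heptan-3-yl (2R)-2-methylbutanoate | C=C([C@H](C[C@H]1OC1(C)C)OC(=O)/C(C)=C\C)[C@@H]1C[C@@H]2O[C@]2(C)[C@H](O)[C@@H]1OC(=O)[C@H](C)CC | target

**Totals and risks**

Total step count: 15 (steps 4 and 5 form a two-step branch). Longest linear sequence: 13 steps (1, 2, 3, 6–15) from acrolein.

Steps most likely to fail:

Step 11 (proposed new method). Halide or a second crotylzinc may open the vinyl epoxide or add twice to the ketimine before the imine–enamine tautomerisation and the ring closure take place, or the sequence may stall at the open-chain ketimine. The fallback uses known chemistry and sets out from nitrile 16. Addition of crotylzinc bromide at 0 °C with immediate cold aqueous acid hydrolysis (the known allylzinc–nitrile ketone synthesis) should give the β,γ-unsaturated cis-epoxy ketone F1. Treatment with LiN(SiMe3)2 in THF at −78 → 0 °C then forms the extended lithium dienolate, whose γ-carbon opens the allylic epoxide carbon in a known type of enolate–epoxide cyclisation, and the route is rejoined at hydroxy enone 21.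

Step 9. Turnover is slow and facial discrimination may be incomplete with a (Z)-allylic alcohol, and the titanium alkoxide may open the sensitive vinyl epoxide.

Step 10. Ammonia or acetate may open the vinyl epoxide, and the α-epoxy aldehyde may epimerise before the nitrile forms. The fallback sets out from epoxy alcohol 13. Dess–Martin oxidation buffered with NaHCO3 gives aldehyde 14, now isolated; condensation with NH2OH·HCl in pyridine gives the aldoxime F2. Dehydration with the Burgess reagent returns the route to nitrile 16.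

Further compounds
F1 | step 11 | (3S)-6-methyl-2-[cis-3-(2-methylbut-3-enoyl)oxiran-2-yl]hepta-1,5-dien-3-yl (Z)-2-methylbut-2-enoate, epoxide configured as in 16, both epimers at the ketone α-carbon | C=CC(C)C(=O)[C@@H]1O[C@@H]1C(=C)[C@H](CC=C(C)C)OC(=O)/C(C)=C\C
F2 | step 10 | aldoxime of cis-epoxy aldehyde 14 | ON=C[C@@H]1O[C@@H]1C(=C)[C@H](CC=C(C)C)OC(=O)/C(C)=C\C
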